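**Plan**

- Retrosynthesis: the exocyclic C11=C13 is taken back to an α-phosphono lactone, whose C7–C11 bond is cut to a C6 diazo(phosphono)acetate on the intact ten-membered ring. The ring is then opened at C1=C10 (phosphonate plus aldehyde), the chain at C5–C6 (alkenylmetal plus Weinreb amide), and the C8 ester and C9 acetate are detached.
- Forward: a C1–C5 alkenyl unit is joined to a C6–C10 unit from 2-deoxy-L-ribose; C6 and the C4–C5 epoxide are set on the open chain; the ten-membered ring is closed by intramolecular Horner–Wadsworth–Emmons olefination; the acyl groups are put on; only then is the γ-lactone annulated by C–H insertion and methylenated.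
- Stereochemistry: C8/C9 come from the sugar, C6 from CBS reduction, C4/C5 from hydroxyl-directed epoxidation under 1,3-allylic strain, C7 from the insertion, C2'/C3' from Sharpless epoxidation of angelyl alcohol followed by invertive chloride opening, and the C1=C10 geometry from the ring-closing olefination.
- Enabling feature: in the lactone ring O6–C12–C11–C7–C6, C11 lies 1,5 to a C7 hydrogen once O6 carries the two-carbon ester. The competing C–H bonds are deactivated: C6–H and C8–H sit α to acyloxy groups and C5–H is an oxirane C–H.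

Key step: step 27

Remark: germacranolide numbering is used (ring C1–C10, lactone C11–C13 with C12 the carbonyl, C14 the ester carbon on C10, C15 the methyl on C4, side-chain atoms primed); 24 and 25 are carried as C10 epimers and 36 is drawn as the expected C11 epimer, both centres being erased later.

**Route**

Step 1
Reactants: 1 methyl angelate
Product: 2 (2Z)-2-methylbut-2-en-1-ol
Conditions: DIBAL-H (2.2 equiv), CH2Cl2, −78 °C; aq. potassium sodium tartrate
Reagents that add atoms: none
Why: DIBAL-H 1,2-reduction of the conjugated ester should stop at the allylic alcohol at low temperature without isomerising the Z olefin.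

Step 2
Reactants: 2 (2Z)-2-methylbut-2-en-1-ol
Product: 3 [(2R,3S)-2,3-dimethyloxiran-2-yl]methanol
Conditions: Ti(OiPr)4 (10 mol %), D-(−)-diethyl tartrate (12 mol %), t-BuOOH, 4 Å molecular sieves, CH2Cl2, −20 °C
Reagents that add atoms: tert-butyl hydroperoxide, CC(C)(C)OO
Why: Sharpless asymmetric epoxidation, in which the Ti(OiPr)4/D-(−)-tartrate complex delivers oxygen to the face that makes C2 R and C3 S, the cis substituent pattern following from the Z olefin.

Step 3
Reactants: 3 [(2R,3S)-2,3-dimethyloxiran-2-yl]methanol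
Product: 4 (2S,3S)-2,3-dimethyloxirane-2-carboxylic acid
Conditions: RuCl3 (2 mol %), NaIO4 (3 equiv), CCl4/MeCN/H2O, rt
Reagents that add atoms: water, O
Why: RuO4-catalysed (Sharpless) oxidation should take the primary alcohol to the acid without opening the epoxide, so both stereocentres are kept.

Step 4
Reactants: 4 (2S,3S)-2,3-dimethyloxirane-2-carboxylic acid
Product: 5 (2R,3R)-3-chloro-2-hydroxy-2-methylbutanoic acid
Conditions: HCl (4 M in 1,4-dioxane), 0 °C → rt
Reagents that add atoms: hydrogen chloride, Cl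
Why: Acid-promoted epoxide opening in which chloride attacks C3 with inversion (SN2), because C2 is quaternary and adjacent to the carboxyl group, giving the (2R,3R) chlorohydrin.

Step 5
Reactants: 5 (2R,3R)-3-chloro-2-hydroxy-2-methylbutanoic acid
Product: 7 (2R,3R)-3-chloro-2-methyl-2-(triethylsilyloxy)butanoic acid, via bis-silyl derivative 6 (not isolated)
Conditions: TESOTf (2.2 equiv), 2,6-lutidine, CH2Cl2, 0 °C → rt; then THF/H2O, rt
Reagents that add atoms: triethylsilyl trifluoromethanesulfonate, CC[Si](CC)(CC)OS(=O)(=O)C(F)(F)F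
Why: Silyl triflate silylation caps the tertiary alcohol and the acid, and the labile silyl ester is hydrolysed by water while the hindered tertiary silyl ether stays.

Step 6
Reactants: 8 hex-1-en-5-yne
Product: 10 (1E)-1-iodo-2-methylhexa-1,5-diene, via alkenyldimethylalane 9 (not isolated)
Conditions: Me3Al (2 equiv), Cp2ZrCl2 (0.2 equiv), CH2Cl2, 0 °C → rt; then I2, THF, −30 → 0 °C
Reagents that add atoms: trimethylaluminium, C[Al](C)C; iodine, II
Why: Negishi zirconium-catalysed carboalumination adds methyl and aluminium syn across the terminal alkyne (methyl on the internal carbon) and iodinolysis with retention gives the E iodide, the isolated vinyl group being inert.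

Step 7
Reactants: 11 2-deoxy-L-ribose
Product: 12 2-deoxy-L-ribono-1,4-lactone
Conditions: Br2, H2O, rt
Reagents that add atoms: none
Why: Bromine-water oxidation of an aldose to its aldonolactone, which leaves the two carbinol stereocentres (later C8 and C9) untouched.

Step 8
Reactants: 12 2-deoxy-L-ribono-1,4-lactone
Product: 13 2,5-dideoxy-5-iodo-L-ribono-1,4-lactone
Conditions: I2, PPh3, imidazole, THF, 0 °C → rt
Reagents that add atoms: iodine, II
Why: Garegg–Samuelsson iodination converts the primary hydroxyl selectively in the presence of the secondary one.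

Step 9
Reactants: 13 2,5-dideoxy-5-iodo-L-ribono-1,4-lactone
Product: 14 3-O-TBS iodo lactone
Conditions: TBSCl, imidazole, DMF, rt
Reagents that add atoms: tert-butyldimethylsilyl chloride, CC(C)(C)[Si](C)(C)Cl
Why: Standard silylation of the remaining secondary alcohol with a group that survives the organometallic, hydride, peracid and amide-base steps ahead.

Step 10
Reactants: 14 3-O-TBS iodo lactone
Product: 15 C10 diethyl phosphonate lactone
Conditions: P(OEt)3 (neat), 150 °C
Reagents that add atoms: triethyl phosphite, CCOP(OCC)OCC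
Why: Michaelis–Arbuzov reaction of the primary iodide installs phosphorus on C10 under neutral conditions that lactone and silyl ether tolerate.

Step 11
Reactants: 15 C10 diethyl phosphonate lactone
Product: 16 γ-hydroxy Weinreb amide
Conditions: MeNH(OMe)·HCl, Me3Al, CH2Cl2, 0 °C → rt
Reagents that add atoms: N,O-dimethylhydroxylamine hydrochloride, CNOC.Cl
Why: Weinreb aminolysis of the γ-lactone by the aluminium amide gives the N-methoxy-N-methylamide and frees O9 without touching the stereocentres.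

Step 12
Reactants: 16 γ-hydroxy Weinreb amide
Product: 17 C9 p-methoxybenzyl ether Weinreb amide
Conditions: 2-(4-methoxybenzyloxy)-4-methylquinoline, MeOTf, MgO, PhCF3, 0 °C → rt
Reagents that add atoms: 2-(4-methoxybenzyloxy)-4-methylquinoline, COc1ccc(COc2cc(C)c3ccccc3n2)cc1
Why: Dudley-type neutral p-methoxybenzyl transfer from the N-methylated quinolinium salt etherifies O9 without acid or base, so the γ-hydroxy amide cannot relactonise, and the resulting ether is a poor leaving group for the later C10 anion.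

Step 13
Reactants: 10 (1E)-1-iodo-2-methylhexa-1,5-diene; 17 C9 p-methoxybenzyl ether Weinreb amide
Product: 20 enone of the C1–C10 chain, via alkenyllithium 18 (not isolated), via alkenylmagnesium bromide 19 (not isolated)
Conditions: 10, t-BuLi (2.0 equiv), Et2O, −78 °C; MgBr2·OEt2, −78 → 0 °C; then 17, THF, −20 → 0 °C; aq. NH4Cl
Reagents that add atoms: none
Why: Weinreb ketone synthesis, in which the alkenyl Grignard reagent (E geometry kept through Li–I exchange and transmetalation) adds once via the stable chelate and, being less basic than the lithium reagent, spares the protons α to phosphorus.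

Step 14
Reactants: 20 enone of the C1–C10 chain
Product: 21 (6S) allylic alcohol
Conditions: (R)-2-methyl-CBS-oxazaborolidine (0.3 equiv), catecholborane (2 equiv), toluene, −78 °C
Reagents that add atoms: none
Why: Corey–Bakshi–Shibata reduction, where the (R)-oxazaborolidine treats the alkenyl group as the large substituent and delivers hydride to give the 6S alcohol under reagent control, catecholborane leaving the vinyl group alone.

Step 15
Reactants: 21 (6S) allylic alcohol
Product: 22 threo (4R,5R) epoxy alcohol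
Conditions: mCPBA (1.1 equiv), NaHCO3, CH2Cl2, −10 → 0 °C
Reagents that add atoms: 3-chloroperoxybenzoic acid, OOC(=O)c1cccc(Cl)c1
Why: Hydroxyl-directed (Henbest) peracid epoxidation: with the C15 methyl cis to C6, 1,3-allylic strain holds H6 in the olefin plane and the hydrogen-bonded peracid attacks syn to the hydroxyl, which gives the threo 4R,5R epoxide, while the monosubstituted alkene is far less nucleophilic.

Step 16
Reactants: 22 threo (4R,5R) epoxy alcohol
Product: 23 C6 triethylsilyl ether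
Conditions: TESCl, imidazole, DMAP (cat.), CH2Cl2, 0 °C
Reagents that add atoms: triethylsilyl chloride, CC[Si](Cl)(CC)CC
Why: Mild silylation protects O6 (and blocks Payne rearrangement) with a group that can later be removed in the presence of the TBS ether.

Step 17
Reactants: 23 C6 triethylsilyl ether
Product: 24 C10 phosphonoacetate
Conditions: LDA (2.2 equiv), THF, −78 °C; ClCO2Me (1.1 equiv), −78 °C; aq. NH4Cl
Reagents that add atoms: methyl chloroformate, COC(=O)Cl
Why: C-Acylation of the α-lithio phosphonate with methyl chloroformate (the second equivalent of base absorbs the more acidic product) builds the phosphonoacetate carrying C14, the C10 configuration being irrelevant.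

Step 18
Reactants: 24 C10 phosphonoacetate
Product: 25 C1 aldehyde
Conditions: OsO4 (2 mol %), NaIO4 (4 equiv), 2,6-lutidine, 1,4-dioxane/H2O (3:1), rt
Reagents that add atoms: osmium tetroxide, O=[Os](=O)(=O)=O (regenerated by NaIO4)
Why: Lemieux–Johnson cleavage turns the only alkene into the C1 aldehyde under buffered conditions that spare the epoxide and the ethers.

Step 19
Reactants: 25 C1 aldehyde
Product: 26 ten-membered epoxy enoate with O6 triethylsilyl
Conditions: LiCl (10 equiv), DBU (5 equiv), MeCN, 1 mM (slow addition of 25), rt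
Reagents that add atoms: none
Why: Intramolecular Horner–Wadsworth–Emmons olefination under Masamune–Roush conditions at high dilution closes C1=C10, and both the usual E preference of phosphonoacetates and the ten-membered ring place C2 and C9 cis on the olefin, which is the required geometry.

Step 20
Reactants: 26 ten-membered epoxy enoate with O6 triethylsilyl
Product: 27 ring C6 alcohol
Conditions: HF·pyridine, pyridine, THF, 0 °C
Reagents that add atoms: none
Why: Selective desilylation, since buffered HF·pyridine cleaves the secondary triethylsilyl ether much faster than the tert-butyldimethylsilyl ether.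

Step 21
Reactants: 27 ring C6 alcohol; 28 diethylphosphonoacetic acid
Product: 29 ring C6 phosphonoacetate
Conditions: DCC, DMAP (cat.), CH2Cl2, 0 °C → rt
Reagents that add atoms: none
Why: Steglich esterification attaches the C11–C12 unit to O6 under neutral conditions that leave the epoxy alcohol configuration intact.

Step 22
Reactants: 29 ring C6 phosphonoacetate
Product: 30 ring C8 alcohol
Conditions: HF·pyridine (excess), pyridine, THF, rt
Reagents that add atoms: none
Why: Prolonged HF·pyridine treatment removes the hindered TBS ether, and the acidic fluoride source avoids the migration of the C6 ester to O8 that basic fluoride could cause.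

Step 23
Reactants: 30 ring C8 alcohol; 7 (2R,3R)-3-chloro-2-methyl-2-(triethylsilyloxy)butanoic acid
Product: 32 ring C8 chlorobutanoate, via acid chloride 31 (not isolated)
Conditions: 7, 1-chloro-N,N,2-trimethylprop-1-en-1-amine, CH2Cl2, 0 °C → rt; then 30, Et3N, DMAP, CH2Cl2, rt
Reagents that add atoms: none
Why: DMAP-catalysed acylation by the α-silyloxy acid chloride (made under neutral conditions with Ghosez's reagent) installs the side chain with its two stereocentres unchanged, at a stage where C8 is not yet flanked by the lactone.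

Step 24
Reactants: 32 ring C8 chlorobutanoate
Product: 33 ring C9 alcohol
Conditions: DDQ, CH2Cl2/pH 7 phosphate buffer (10:1), 0 °C → rt
Reagents that add atoms: none
Why: Oxidative cleavage of the p-methoxybenzyl ether by DDQ is neutral and spares the epoxide, silyl ether, esters and phosphonoacetate.

Step 25
Reactants: 33 ring C9 alcohol
Product: 34 ring C9 acetate
Conditions: Ac2O, pyridine, DMAP (cat.), CH2Cl2, 0 °C → rt
Reagents that add atoms: acetic anhydride, CC(=O)OC(C)=O
Why: DMAP-catalysed acetylation of the only free hydroxyl, the tertiary one being silylated.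

Step 26
Reactants: 34 ring C9 acetate
Product: 35 C6 diazo(phosphono)acetate
Conditions: 4-acetamidobenzenesulfonyl azide, DBU, MeCN, 0 °C
Reagents that add atoms: 4-acetamidobenzenesulfonyl azide, CC(=O)Nc1ccc(cc1)S(=O)(=O)N=[N+]=[N-]
Why: Regitz diazo transfer to the doubly activated methylene of the phosphonoacetate gives the carbenoid precursor.

Step 27
Reactants: 35 C6 diazo(phosphono)acetate
Product: 36 α-phosphono γ-lactone fused to the ten-membered ring
Conditions: Rh2(OAc)4 (2 mol %), CH2Cl2, reflux, 5 mM (slow addition of 35)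
Reagents that add atoms: none
Why: Rh2(OAc)4 decomposes the diazo ester with loss of N2 to an electrophilic rhodium carbenoid at C11, which inserts into a C7–H bond through a concerted three-centre transition state with retention at C7. The closest known reaction type is the dirhodium-catalysed 1,5 C–H insertion of α-diazo-α-(dialkoxyphosphoryl)acetates of secondary alcohols to α-phosphono-γ-butyrolactones. The five-membered lactone O6–C12–C11–C7–C6 closes in the 1,5 mode on the preformed ten-membered ring. At C7 the hydrogen replaced should be the one trans to O6 and to the bulky C8 ester, which gives the less strained trans-fused lactone (7R), and C11 is expected with phosphorus trans to C8, a centre that is epimerisable and removed in step 28. The step needs C7–H to win over C6–H, C5–H, C8–H and the oxygen lone pairs: C6–H, C8–H and C9–H are deactivated by their acyloxy groups, the oxirane C5–H by its high s-character, the only alkene is remote and electron-poor, and 1,5-insertion is the kinetically preferred mode for ester-tethered acceptor/acceptor carbenoids. High dilution and slow addition suppress carbene dimerisation, and the phosphoryl group is kept as the handle for the methylene group.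

Step 28
Reactants: 36 α-phosphono γ-lactone fused to the ten-membered ring
Product: 37 O-silylated α-methylene lactone
Conditions: KOtBu (1.0 equiv), THF, 0 °C; then paraformaldehyde, 0 °C → rt
Reagents that add atoms: formaldehyde (as paraformaldehyde), C=O
Why: Horner–Wadsworth–Emmons olefination of the α-phosphono lactone anion with formaldehyde creates C11=C13 and erases the C11 stereocentre, the single equivalent of base being consumed by the acidic C11–H before it can touch the esters.

Step 29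
Reactants: 37 O-silylated α-methylene lactone
Product: 38 CNP0185503.5 (target)
Conditions: HF·pyridine, pyridine, THF, 0 °C → rt
Reagents that add atoms: none
Why: Fluoride-mediated desilylation with buffered HF·pyridine frees the tertiary alcohol under conditions tolerated by trisubstituted epoxides, α-methylene lactones and esters, and avoids the base that would close the chlorohydrin to an epoxide.

**Compound list**

1 | methyl angelate, methyl (2Z)-2-methylbut-2-enoate | C/C=C(/C)C(=O)OC | starting material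
2 | (2Z)-2-methylbut-2-en-1-ol (angelyl alcohol) | C/C=C(/C)CO | intermediate
3 | [(2R,3S)-2,3-dimethyloxiran-2-yl]methanol | OC[C@@]1(C)O[C@H]1C | intermediate
4 | (2S,3S)-2,3-dimethyloxirane-2-carboxylic acid | OC(=O)[C@@]1(C)O[C@H]1C | intermediate
5 | (2R,3R)-3-chloro-2-hydroxy-2-methylbutanoic acid | OC(=O)[C@@](C)(O)[C@@H](C)Cl | intermediate
6 | triethylsilyl (2R,3R)-3-chloro-2-methyl-2-(triethylsilyloxy)butanoate | CC[Si](CC)(CC)OC(=O)[C@@](C)(O[Si](CC)(CC)CC)[C@@H](C)Cl | intermediate (not isolated)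
7 | (2R,3R)-3-chloro-2-methyl-2-(triethylsilyloxy)butanoic acid | OC(=O)[C@@](C)(O[Si](CC)(CC)CC)[C@@H](C)Cl | intermediate
8 | hex-1-en-5-yne | C=CCCC#C | starting material
9 | dimethyl[(1E)-2-methylhexa-1,5-dien-1-yl]alane | C=CCC/C(C)=C/[Al](C)C | intermediate (not isolated)
10 | (1E)-1-iodo-2-methylhexa-1,5-diene | C=CCC/C(C)=C/I | intermediate
11 | 2-deoxy-L-ribose | O=CC[C@@H](O)[C@@H](O)CO | starting material
12 | 2-deoxy-L-ribono-1,4-lactone, (4R,5S)-4-hydroxy-5-(hydroxymethyl)oxolan-2-one | O=C1C[C@@H](O)[C@H](CO)O1 | intermediate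
13 | 2,5-dideoxy-5-iodo-L-ribono-1,4-lactone | O=C1C[C@@H](O)[C@H](CI)O1 | intermediate
14 | 3-O-(tert-butyldimethylsilyl)-2,5-dideoxy-5-iodo-L-ribono-1,4-lactone | O=C1C[C@@H](O[Si](C)(C)C(C)(C)C)[C@H](CI)O1 | intermediate
15 | 3-O-(tert-butyldimethylsilyl)-2,5-dideoxy-5-(diethoxyphosphoryl)-L-ribono-1,4-lactone | O=C1C[C@@H](O[Si](C)(C)C(C)(C)C)[C@H](CP(=O)(OCC)OCC)O1 | intermediate
16 | (3R,4R)-3-(tert-butyldimethylsilyloxy)-5-(diethoxyphosphoryl)-4-hydroxy-N-methoxy-N-methylpentanamide | CON(C)C(=O)C[C@@H](O[Si](C)(C)C(C)(C)C)[C@@H](O)CP(=O)(OCC)OCC | intermediate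
17 | (3R,4R)-3-(tert-butyldimethylsilyloxy)-5-(diethoxyphosphoryl)-N-methoxy-4-(4-methoxybenzyloxy)-N-methylpentanamide | CON(C)C(=O)C[C@@H](O[Si](C)(C)C(C)(C)C)[C@@H](OCc1ccc(OC)cc1)CP(=O)(OCC)OCC | intermediate
18 | [(1E)-2-methylhexa-1,5-dien-1-yl]lithium | C=CCC/C(C)=C/[Li] | intermediate (not isolated)
19 | [(1E)-2-methylhexa-1,5-dien-1-yl]magnesium bromide | C=CCC/C(C)=C/[Mg]Br | intermediate (not isolated)
20 | diethyl [(2R,3R,6E)-3-(tert-butyldimethylsilyloxy)-2-(4-methoxybenzyloxy)-7-methyl-5-oxoundeca-6,10-dien-1-yl]phosphonate | C=CCC/C(C)=C/C(=O)C[C@@H](O[Si](C)(C)C(C)(C)C)[C@@H](OCc1ccc(OC)cc1)CP(=O)(OCC)OCC | intermediate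
21 | diethyl [(2R,3R,5S,6E)-3-(tert-butyldimethylsilyloxy)-5-hydroxy-2-(4-methoxybenzyloxy)-7-methylundeca-6,10-dien-1-yl]phosphonate | C=CCC/C(C)=C/[C@@H](O)C[C@@H](O[Si](C)(C)C(C)(C)C)[C@@H](OCc1ccc(OC)cc1)CP(=O)(OCC)OCC | intermediate
22 | diethyl [(2R,3R,5S)-5-[(2R,3R)-3-(but-3-en-1-yl)-3-methyloxiran-2-yl]-3-(tert-butyldimethylsilyloxy)-5-hydroxy-2-(4-methoxybenzyloxy)pentyl]phosphonate | C=CCC[C@@]1(C)O[C@@H]1[C@@H](O)C[C@@H](O[Si](C)(C)C(C)(C)C)[C@@H](OCc1ccc(OC)cc1)CP(=O)(OCC)OCC | intermediate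
23 | diethyl [(2R,3R,5S)-5-[(2R,3R)-3-(but-3-en-1-yl)-3-methyloxiran-2-yl]-3-(tert-butyldimethylsilyloxy)-2-(4-methoxybenzyloxy)-5-(triethylsilyloxy)pentyl]phosphonate | C=CCC[C@@]1(C)O[C@@H]1[C@@H](O[Si](CC)(CC)CC)C[C@@H](O[Si](C)(C)C(C)(C)C)[C@@H](OCc1ccc(OC)cc1)CP(=O)(OCC)OCC | intermediate
24 | methyl (3R,4R,6S)-6-[(2R,3R)-3-(but-3-en-1-yl)-3-methyloxiran-2-yl]-4-(tert-butyldimethylsilyloxy)-2-(diethoxyphosphoryl)-3-(4-methoxybenzyloxy)-6-(triethylsilyloxy)hexanoate (C2 epimers) | C=CCC[C@@]1(C)O[C@@H]1[C@@H](O[Si](CC)(CC)CC)C[C@@H](O[Si](C)(C)C(C)(C)C)[C@@H](OCc1ccc(OC)cc1)C(C(=O)OC)P(=O)(OCC)OCC | intermediate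
25 | methyl (3R,4R,6S)-4-(tert-butyldimethylsilyloxy)-2-(diethoxyphosphoryl)-3-(4-methoxybenzyloxy)-6-[(2R,3R)-3-methyl-3-(3-oxopropyl)oxiran-2-yl]-6-(triethylsilyloxy)hexanoate (C2 epimers) | O=CCC[C@@]1(C)O[C@@H]1[C@@H](O[Si](CC)(CC)CC)C[C@@H](O[Si](C)(C)C(C)(C)C)[C@@H](OCc1ccc(OC)cc1)C(C(=O)OC)P(=O)(OCC)OCC | intermediate
26 | methyl (1(10)E,4R,5R,6S,8R,9S)-8-(tert-butyldimethylsilyloxy)-4,5-epoxy-9-(4-methoxybenzyloxy)-6-(triethylsilyloxy)-11,12,13-trinorgermacr-1(10)-en-14-oate | CC[Si](CC)(CC)O[C@H]1C[C@@H](O[Si](C)(C)C(C)(C)C)[C@@H](OCc3ccc(OC)cc3)/C(C(=O)OC)=C\CC[C@@]2(C)O[C@H]12 | intermediate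
27 | methyl (1(10)E,4R,5R,6S,8R,9S)-8-(tert-butyldimethylsilyloxy)-4,5-epoxy-6-hydroxy-9-(4-methoxybenzyloxy)-11,12,13-trinorgermacr-1(10)-en-14-oate | O[C@H]1C[C@@H](O[Si](C)(C)C(C)(C)C)[C@@H](OCc3ccc(OC)cc3)/C(C(=O)OC)=C\CC[C@@]2(C)O[C@H]12 | intermediate
28 | diethylphosphonoacetic acid | CCOP(=O)(OCC)CC(=O)O | starting material
29 | methyl (1(10)E,4R,5R,6S,8R,9S)-8-(tert-butyldimethylsilyloxy)-6-[(diethoxyphosphoryl)acetoxy]-4,5-epoxy-9-(4-methoxybenzyloxy)-11,12,13-trinorgermacr-1(10)-en-14-oate | CCOP(=O)(OCC)CC(=O)O[C@H]1C[C@@H](O[Si](C)(C)C(C)(C)C)[C@@H](OCc3ccc(OC)cc3)/C(C(=O)OC)=C\CC[C@@]2(C)O[C@H]12 | intermediate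
30 | methyl (1(10)E,4R,5R,6S,8R,9S)-6-[(diethoxyphosphoryl)acetoxy]-4,5-epoxy-8-hydroxy-9-(4-methoxybenzyloxy)-11,12,13-trinorgermacr-1(10)-en-14-oate | CCOP(=O)(OCC)CC(=O)O[C@H]1C[C@@H](O)[C@@H](OCc3ccc(OC)cc3)/C(C(=O)OC)=C\CC[C@@]2(C)O[C@H]12 | intermediate
31 | (2S,3R)-3-chloro-2-methyl-2-(triethylsilyloxy)butanoyl chloride | ClC(=O)[C@@](C)(O[Si](CC)(CC)CC)[C@@H](C)Cl | intermediate (not isolated)
32 | methyl (1(10)E,4R,5R,6S,8R,9S)-8-[(2R,3R)-3-chloro-2-methyl-2-(triethylsilyloxy)butanoyloxy]-6-[(diethoxyphosphoryl)acetoxy]-4,5-epoxy-9-(4-methoxybenzyloxy)-11,12,13-trinorgermacr-1(10)-en-14-oate | CCOP(=O)(OCC)CC(=O)O[C@H]1C[C@@H](OC(=O)[C@@](C)(O[Si](CC)(CC)CC)[C@@H](C)Cl)[C@@H](OCc3ccc(OC)cc3)/C(C(=O)OC)=C\CC[C@@]2(C)O[C@H]12 | intermediate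
33 | methyl (1(10)E,4R,5R,6S,8R,9S)-8-[(2R,3R)-3-chloro-2-methyl-2-(triethylsilyloxy)butanoyloxy]-6-[(diethoxyphosphoryl)acetoxy]-4,5-epoxy-9-hydroxy-11,12,13-trinorgermacr-1(10)-en-14-oate | CCOP(=O)(OCC)CC(=O)O[C@H]1C[C@@H](OC(=O)[C@@](C)(O[Si](CC)(CC)CC)[C@@H](C)Cl)[C@@H](O)/C(C(=O)OC)=C\CC[C@@]2(C)O[C@H]12 | intermediate
34 | methyl (1(10)E,4R,5R,6S,8R,9S)-9-acetoxy-8-[(2R,3R)-3-chloro-2-methyl-2-(triethylsilyloxy)butanoyloxy]-6-[(diethoxyphosphoryl)acetoxy]-4,5-epoxy-11,12,13-trinorgermacr-1(10)-en-14-oate | CCOP(=O)(OCC)CC(=O)O[C@H]1C[C@@H](OC(=O)[C@@](C)(O[Si](CC)(CC)CC)[C@@H](C)Cl)[C@@H](OC(C)=O)/C(C(=O)OC)=C\CC[C@@]2(C)O[C@H]12 | intermediate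
35 | methyl (1(10)E,4R,5R,6S,8R,9S)-9-acetoxy-8-[(2R,3R)-3-chloro-2-methyl-2-(triethylsilyloxy)butanoyloxy]-6-[diazo(diethoxyphosphoryl)acetoxy]-4,5-epoxy-11,12,13-trinorgermacr-1(10)-en-14-oate | CCOP(=O)(OCC)C(=[N+]=[N-])C(=O)O[C@H]1C[C@@H](OC(=O)[C@@](C)(O[Si](CC)(CC)CC)[C@@H](C)Cl)[C@@H](OC(C)=O)/C(C(=O)OC)=C\CC[C@@]2(C)O[C@H]12 | intermediate
36 | methyl (1(10)E,4R,5R,6S,7R,8R,9S,11S)-9-acetoxy-8-[(2R,3R)-3-chloro-2-methyl-2-(triethylsilyloxy)butanoyloxy]-11-(diethoxyphosphoryl)-4,5-epoxy-13-norgermacr-1(10)-en-12,6-olid-14-oate | CCOP(=O)(OCC)[C@@H]1C(=O)O[C@H]2[C@H]1[C@@H](OC(=O)[C@@](C)(O[Si](CC)(CC)CC)[C@@H](C)Cl)[C@@H](OC(C)=O)/C(C(=O)OC)=C\CC[C@@]1(C)O[C@H]21 | intermediate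
37 | methyl (1(10)E,4R,5R,6S,7R,8R,9S)-9-acetoxy-8-[(2R,3R)-3-chloro-2-methyl-2-(triethylsilyloxy)butanoyloxy]-4,5-epoxygermacra-1(10),11(13)-dien-12,6-olid-14-oate | C=C1C(=O)O[C@H]2[C@H]1[C@@H](OC(=O)[C@@](C)(O[Si](CC)(CC)CC)[C@@H](C)Cl)[C@@H](OC(C)=O)/C(C(=O)OC)=C\CC[C@@]1(C)O[C@H]21 | intermediate
38 | CNP0185503.5, methyl (1(10)E,4R,5R,6S,7R,8R,9S)-9-acetoxy-8-[(2R,3R)-3-chloro-2-hydroxy-2-methylbutanoyloxy]-4,5-epoxygermacra-1(10),11(13)-dien-12,6-olid-14-oate | C=C1C(=O)O[C@H]2[C@H]1[C@@H](OC(=O)[C@@](C)(O)[C@@H](C)Cl)[C@@H](OC(C)=O)/C(C(=O)OC)=C\CC[C@@]1(C)O[C@H]21 | target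

**Step count and risks**

Total step count: 29 (side chain 1–5, alkenyl iodide 6, main line 7–29). Longest linear sequence: 23 steps, from 2-deoxy-L-ribose 11 to 38 (steps 7–29).

The three steps most likely to fail:

1. Step 27 (C–H insertion). The carbenoid may be consumed before it reaches C7–H: by attack of the epoxide oxygen (ylide formation followed by deoxygenation or ring expansion), by insertion into C6–H to a β-lactone, or by dimerisation because the C7 hydrogens, flanked by two acyloxy-bearing carbons, are electron-poor. Insertion into the other C7 hydrogen would give the cis-fused lactone. Fallback: the insertion is moved forward to a stage where C8 and C9 still carry ethers and C7–H is more hydridic. Setting out from 29, diazo transfer (4-acetamidobenzenesulfonyl azide, DBU) should give the ether-protected diazo ester F1. Rh2(O2CCPh3)4, whose bulky carboxylates disfavour the tertiary C8–H, should then close the α-phosphono lactone F2, and KOtBu/paraformaldehyde should give the α-methylene lactone F3. HF·pyridine would free the C8 alcohol F4, acylation with acid chloride 31 (Et3N, DMAP) would give the C8 ester F5, and DDQ would give the C9 alcohol F6. Acetylation (Ac2O, pyridine, DMAP) comes back to the route at 37.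

2. Step 19 (ring closure). Intermolecular olefination to oligomers may outrun closure of the strained ten-membered ring, and the C10 anion may expel the C9 benzyloxy group. Fallback: ring-closing metathesis in place of olefination. Setting out from 24, Horner–Wadsworth–Emmons reaction with formaldehyde (K2CO3, aq. HCHO, THF) should give the 2-substituted acrylate F7, which already carries the C1 vinyl group. The second-generation Hoveyda–Grubbs catalyst in hot, dilute toluene should then close C1=C10 with loss of ethene, the ring enforcing the cis arrangement of C2 and C9, and return to 26.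

3. Step 13 (fragment union). The basic alkenylmetal may abstract a proton α to phosphorus (or α to the amide, with loss of the C8 silyloxy group) instead of adding to the amide. Fallback: a non-basic chromium-mediated addition. Setting out from 17, DIBAL-H (THF, −78 °C) should give the aldehyde F8. Nozaki–Hiyama–Kishi coupling with 10 (CrCl2, NiCl2 cat., DMSO) should give the allylic alcohol F9 as a mixture of C6 epimers, and Dess–Martin oxidation converges on enone 20, from which C6 is set as before.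

**Further compounds**

F1 | step 27 | methyl (1(10)E,4R,5R,6S,8R,9S)-8-(tert-butyldimethylsilyloxy)-6-[diazo(diethoxyphosphoryl)acetoxy]-4,5-epoxy-9-(4-methoxybenzyloxy)-11,12,13-trinorgermacr-1(10)-en-14-oate | CCOP(=O)(OCC)C(=[N+]=[N-])C(=O)O[C@H]1C[C@@H](O[Si](C)(C)C(C)(C)C)[C@@H](OCc3ccc(OC)cc3)/C(C(=O)OC)=C\CC[C@@]2(C)O[C@H]12
F2 | step 27 | methyl (1(10)E,4R,5R,6S,7S,8R,9S,11S)-8-(tert-butyldimethylsilyloxy)-11-(diethoxyphosphoryl)-4,5-epoxy-9-(4-methoxybenzyloxy)-13-norgermacr-1(10)-en-12,6-olid-14-oate | CCOP(=O)(OCC)[C@@H]1C(=O)O[C@H]2[C@H]1[C@@H](O[Si](C)(C)C(C)(C)C)[C@@H](OCc3ccc(OC)cc3)/C(C(=O)OC)=C\CC[C@@]1(C)O[C@H]21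
F3 | step 27 | methyl (1(10)E,4R,5R,6S,7S,8R,9S)-8-(tert-butyldimethylsilyloxy)-4,5-epoxy-9-(4-methoxybenzyloxy)germacra-1(10),11(13)-dien-12,6-olid-14-oate | C=C1C(=O)O[C@H]2[C@H]1[C@@H](O[Si](C)(C)C(C)(C)C)[C@@H](OCc3ccc(OC)cc3)/C(C(=O)OC)=C\CC[C@@]1(C)O[C@H]21
F4 | step 27 | methyl (1(10)E,4R,5R,6S,7R,8R,9S)-4,5-epoxy-8-hydroxy-9-(4-methoxybenzyloxy)germacra-1(10),11(13)-dien-12,6-olid-14-oate | C=C1C(=O)O[C@H]2[C@H]1[C@@H](O)[C@@H](OCc3ccc(OC)cc3)/C(C(=O)OC)=C\CC[C@@]1(C)O[C@H]21
F5 | step 27 | methyl (1(10)E,4R,5R,6S,7R,8R,9S)-8-[(2R,3R)-3-chloro-2-methyl-2-(triethylsilyloxy)butanoyloxy]-4,5-epoxy-9-(4-methoxybenzyloxy)germacra-1(10),11(13)-dien-12,6-olid-14-oate | C=C1C(=O)O[C@H]2[C@H]1[C@@H](OC(=O)[C@@](C)(O[Si](CC)(CC)CC)[C@@H](C)Cl)[C@@H](OCc3ccc(OC)cc3)/C(C(=O)OC)=C\CC[C@@]1(C)O[C@H]21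
F6 | step 27 | methyl (1(10)E,4R,5R,6S,7R,8R,9S)-8-[(2R,3R)-3-chloro-2-methyl-2-(triethylsilyloxy)butanoyloxy]-4,5-epoxy-9-hydroxygermacra-1(10),11(13)-dien-12,6-olid-14-oate | C=C1C(=O)O[C@H]2[C@H]1[C@@H](OC(=O)[C@@](C)(O[Si](CC)(CC)CC)[C@@H](C)Cl)[C@@H](O)/C(C(=O)OC)=C\CC[C@@]1(C)O[C@H]21
F7 | step 19 | methyl (3S,4R,6S)-6-[(2R,3R)-3-(but-3-en-1-yl)-3-methyloxiran-2-yl]-4-(tert-butyldimethylsilyloxy)-3-(4-methoxybenzyloxy)-2-methylidene-6-(triethylsilyloxy)hexanoate | C=CCC[C@@]1(C)O[C@@H]1[C@@H](O[Si](CC)(CC)CC)C[C@@H](O[Si](C)(C)C(C)(C)C)[C@@H](OCc1ccc(OC)cc1)C(=C)C(=O)OC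
F8 | step 13 | diethyl [(2R,3R)-3-(tert-butyldimethylsilyloxy)-2-(4-methoxybenzyloxy)-5-oxopentyl]phosphonate | O=CC[C@@H](O[Si](C)(C)C(C)(C)C)[C@@H](OCc1ccc(OC)cc1)CP(=O)(OCC)OCC
F9 | step 13 | diethyl [(2R,3R,6E)-3-(tert-butyldimethylsilyloxy)-5-hydroxy-2-(4-methoxybenzyloxy)-7-methylundeca-6,10-dien-1-yl]phosphonate (C5 epimers) | C=CCC/C(C)=C/C(O)C[C@@H](O[Si](C)(C)C(C)(C)C)[C@@H](OCc1ccc(OC)cc1)CP(=O)(OCC)OCC
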